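**Plan**

1. Retrosynthetic cuts: C6–Cl back to C6–OH (SN2). C5–C6 (Ni/Cr closure of the ten-membered ring). C3–C4 (Cr 2-bromoallylation). O7–C19 and the C7/C8 oxygens (lactonisation after syn-dihydroxylation of a Z-C7=C8 olefin). C8–C9 (Ni/Cr coupling). The enone is carried as a 12-silyloxy-14-acetoxy cyclohexane. Then C1–C10 (key step) and C1–C14 (alkenyllithium addition).
2. Enabling feature: in the ring C1–C14–C13–C12–C11–C10, quaternary C1 lies between oxygenated C2 and C14. C14 is the enone β-carbon and can be held as a ketone 1,3 to O12. The unit C14(=O)–C1(quaternary)–C2(OH) is the retron of a semipinacol shift of a 2,3-epoxy alcohol.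
3. Key event: a cyclopentenol (C14, C13, C12, C11, C10) that carries the C1–C2 epoxide on C14 takes C1 into the ring when alkenyl C10 migrates from C14 to C1. One isomerisation makes the C1–C10 bond, the quaternary centre and the six-membered ring, and frees 2-OH as a directing group.
4. Ring order in the forward direction: cyclopentenone, then six-membered ring (step 9), γ-lactone (step 27), ten-membered ring (step 32), enone (step 33), chloride (step 34).
5. Stereochemistry: C1/C2 from Sharpless epoxidation and the stereospecific shift. C10/C11 from 2-OH-directed hydrogenation. C9 from Felkin–Anh reduction. C7/C8 from syn-osmylation anti to the ring. C17 from the Roche ester. C3 from Cornforth/polar Felkin–Anh addition. C6 from a ligand-controlled Ni/Cr addition followed by inversion. C12 (from starting material 1) and C14 are temporary.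

Key step: step 9

Remark: briarane numbering is used for all intermediates. C1 is the quaternary fusion carbon (bears C15H3). C2 and C3 are CHOAc, C4 is CH2, C5 bears =C16H2, C6 is CHCl, C7 is the lactone OCH, C8 is COH, C9 is CHOAc, C10 is the fusion CH, C11 bears C20H3, C12 is C=O, C13=C14 is the olefin, C17 bears C18H3, and C19 is the lactone C=O. β is the face of the six-membered ring that carries C15H3; α is the other face.

**Step 1**
Reactants: 1 (S)-4-(tert-butyldimethylsilyloxy)cyclopent-2-en-1-one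
Product: 2 trans-4-TBSO-3-methyl-1-(trimethylsilyloxy)cyclopent-1-ene
Conditions: MeLi, CuI, Et2O, 0 °C; then 1, TMSCl, THF, −78 °C
Reagents that add atoms: methyllithium, [Li]C; chlorotrimethylsilane, C[Si](C)(C)Cl
Why: Gilman cuprate 1,4-addition anti to the OTBS group with in-situ O-silylation of the enolate; the new C11 centre is made planar again in step 2.

**Step 2**
Reactants: 2 trans-4-TBSO-3-methyl-1-(trimethylsilyloxy)cyclopent-1-ene
Product: 3 (S)-4-TBSO-3-methylcyclopent-2-en-1-one
Conditions: Pd(OAc)2, MeCN, rt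
Reagents that add atoms: none
Why: Saegusa–Ito oxidation (Pd(II) enolate, β-hydride elimination of H11) restores the enone with C20H3 on C11 and leaves C12 untouched.

**Step 3**
Reactants: 3 (S)-4-TBSO-3-methylcyclopent-2-en-1-one
Product: 4 (S)-4-TBSO-2-iodo-3-methylcyclopent-2-en-1-one
Conditions: I2, PhI(OCOCF3)2, pyridine, CH2Cl2, rt
Reagents that add atoms: iodine, II
Why: α-iodination of a β-substituted enone with the I2/hypervalent-iodine/pyridine system, which works where plain I2/pyridine is slow.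

**Step 4**
Reactants: 4 (S)-4-TBSO-2-iodo-3-methylcyclopent-2-en-1-one
Product: 5 (S)-2-(benzyloxymethyl)-4-TBSO-3-methylcyclopent-2-en-1-one (ring = C14, C10, C11, C12, C13; CH2OBn = C9)
Conditions: Bu3SnCH2OBn, Pd2(dba)3 (cat.), AsPh3, CuI (cat.), NMP, 50 °C
Reagents that add atoms: (benzyloxymethyl)tributylstannane, CCCC[Sn](CCCC)(CCCC)COCc1ccccc1
Why: Stille coupling of an α-iodoenone with an alkoxymethylstannane under neutral conditions puts C9 on sp2 C10, where the β-alkoxy ketone cannot eliminate.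

**Step 5**
Reactants: 6 but-2-yn-1-ol
Product: 8 (E)-3-iodobut-2-en-1-ol, via O,C-bis(chlorozirconocene) adduct 7 (not isolated)
Conditions: Cp2Zr(H)Cl (2.2 equiv), THF, rt; I2, 0 °C; aq. work-up
Reagents that add atoms: iodine, II
Why: Hydrozirconation–iodination: syn addition with Zr on the less hindered, methyl-bearing alkyne carbon, then iodinolysis with retention, gives the E-iodide (CH3 cis to CH2OH).

**Step 6**
Reactants: 8 (E)-3-iodobut-2-en-1-ol; 5 (S)-2-(benzyloxymethyl)-4-TBSO-3-methylcyclopent-2-en-1-one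
Product: 10 cyclopentenol diol (C14 tertiary alcohol bearing the E-C1(CH3)=C2H–C3H2OH group trans to OTBS), via dilithio species 9 (not isolated)
Conditions: 8, t-BuLi (3 equiv), Et2O, −78 °C; then 5, LaCl3·2LiCl (cat.), THF, −78 °C; aq. work-up
Reagents that add atoms: none
Why: Iodine–lithium exchange with retention of geometry and 1,2-addition of the alkenyllithium to the enone from the face anti to OTBS; the C14 configuration is of no consequence because C14 becomes sp2 in step 9.

**Step 7**
Reactants: 10 cyclopentenol diol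
Product: 11 epoxy diol (C1–C2 epoxide, 1R,2S)
Conditions: Ti(OiPr)4 (cat.), L-(+)-diethyl tartrate (cat.), t-BuOOH, 4 Å MS, CH2Cl2, −20 °C
Reagents that add atoms: tert-butyl hydroperoxide, CC(C)(C)OO
Why: Sharpless asymmetric epoxidation of the primary allylic alcohol sets C1 and C2 under reagent control (same face as for geraniol with the L-tartrate) and spares the ring olefin, which is allylic only to a tertiary alcohol.

**Step 8**
Reactants: 11 epoxy diol
Product: 12 epoxy alcohol, 3-O-TBS ether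
Conditions: TBSCl, imidazole, CH2Cl2, 0 °C
Reagents that add atoms: tert-butyldimethylsilyl chloride, CC(C)(C)[Si](C)(C)Cl
Why: Selective silylation of the primary alcohol beside the tertiary one blocks Payne migration and later hemiketal formation.

**Step 9**
Reactants: 12 epoxy alcohol, 3-O-TBS ether
Product: 13 (2S,5S)-3-(benzyloxymethyl)-5-TBSO-2-[(R)-2-TBSO-1-hydroxyethyl]-2,4-dimethylcyclohex-3-en-1-one (14-ketone, C10=C11 olefin, free 2-OH)
Conditions: ZnBr2 (20 mol %), CH2Cl2, 0 °C to rt
Reagents that add atoms: none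
Why: Zn(II) binds the epoxide oxygen, the tertiary C1–O bond ionises and, in concert, the antiperiplanar alkenyl carbon C10 shifts from carbinol C14 to C1 while C14–OH collapses to the ketone, so that C1 is inserted into the five-membered ring (semipinacol rearrangement of a 2,3-epoxy alcohol in its ring-expanding form, well known for tertiary α-hydroxy epoxides). No ring is closed in the Baldwin sense: the cyclopentene C14–C13–C12–C11–C10 is enlarged by a 1,2-shift to the cyclohexene C1–C14–C13–C12–C11–C10. C1 forms with inversion at the epoxide carbon, so its configuration follows from the Sharpless epoxide and the E-olefin geometry, C2 keeps its C–O bond and configuration, and C14 becomes sp2. The step needs migration of C10 rather than C13H2, which the far higher migratory aptitude of an alkenyl over a primary alkyl carbon secures, and it needs opening at C1 rather than C2, which the tertiary against secondary cation character secures. Ionisation of the tertiary allylic C14–OH is the competing path and is held back by the inductive effect of the adjacent epoxide and by the mild, catalytic Lewis acid. The product cannot conjugate through quaternary C1, has O14 placed 1,3 to O12 (the latent enone), and has 2-OH free for step 10.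

**Step 10**
Reactants: 13 cyclohexenone with C10=C11 olefin
Product: 14 (2S,3S,4R,5S)-cyclohexanone (H10 and H11 both α; C9 and C20H3 both β)
Conditions: [Ir(cod)(PCy3)(py)]PF6 (cat.), H2 (50 bar), CH2Cl2, rt
Reagents that add atoms: none
Why: Hydroxyl-directed homogeneous hydrogenation with the Crabtree catalyst: Ir bound to the homoallylic 2-OH on the α substituent of C1 delivers both hydrogens syn to the α face of the tetrasubstituted olefin, setting C10 and C11, while OTBS sits on the β face.

**Step 11**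
Reactants: 14 cyclohexanone
Product: 15 2,14-diol (14β, equatorial alcohol)
Conditions: NaBH4, MeOH, 0 °C
Reagents that add atoms: none
Why: Borohydride reduction by axial attack on the face opposite the axial C15H3 should give the equatorial alcohol; this centre is temporary.

**Step 12**
Reactants: 15 2,14-diol
Product: 16 2,14-diacetate
Conditions: Ac2O, pyridine, DMAP (cat.), CH2Cl2, rt
Reagents that add atoms: acetic anhydride, CC(=O)OC(C)=O
Why: Acetylation installs the permanent 2-acetate and, in the same operation, the 14-acetate that serves as the leaving group of the latent enone.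

**Step 13**
Reactants: 16 2,14-diacetate
Product: 17 C9 primary alcohol
Conditions: H2 (1 atm), Pd/C, EtOAc, rt
Reagents that add atoms: none
Why: Hydrogenolysis of the benzyl ether; no olefin is present and silyl ethers and acetates are inert.

**Step 14**
Reactants: 17 C9 primary alcohol
Product: 18 C9 aldehyde
Conditions: Dess–Martin periodinane, CH2Cl2, 0 °C to rt
Reagents that add atoms: none
Why: Dess–Martin oxidation under near-neutral conditions; the equatorial formyl group is also the stable epimer at C10.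

**Step 15**
Reactants: 19 methyl (S)-3-hydroxy-2-methylpropanoate
Product: 20 methyl (S)-3-TBSO-2-methylpropanoate
Conditions: TBSCl, imidazole, DMF, rt
Reagents that add atoms: tert-butyldimethylsilyl chloride, CC(C)(C)[Si](C)(C)Cl
Why: Standard silylation; the stereocentre becomes C17.

**Step 16**
Reactants: 20 methyl (S)-3-TBSO-2-methylpropanoate
Product: 21 (S)-3-TBSO-2-methylpropanal
Conditions: DIBAL-H, CH2Cl2, −78 °C; Rochelle salt work-up
Reagents that add atoms: none
Why: Partial reduction of the ester through the stable tetrahedral aluminium acetal at low temperature.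

**Step 17**
Reactants: 21 (S)-3-TBSO-2-methylpropanal
Product: 22 (R)-tert-butyldimethyl(2-methylbut-3-ynyloxy)silane
Conditions: Ohira–Bestmann reagent, K2CO3, MeOH, 0 °C to rt
Reagents that add atoms: dimethyl (1-diazo-2-oxopropyl)phosphonate, CC(=O)C(=[N+]=[N-])P(=O)(OC)OC
Why: Seyferth–Gilbert homologation in the Ohira–Bestmann variant, mild enough to keep the α-stereocentre of this aldehyde class.

**Step 18**
Reactants: 22 (R)-tert-butyldimethyl(2-methylbut-3-ynyloxy)silane
Product: 24 (R)-5-TBSO-4-methylpent-2-yn-1-ol, via lithium acetylide 23 (not isolated)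
Conditions: n-BuLi, THF, −78 °C; (CH2O)n, −78 °C to rt
Reagents that add atoms: paraformaldehyde (as formaldehyde), C=O
Why: Acetylide hydroxymethylation adds C6.

**Step 19**
Reactants: 24 (R)-5-TBSO-4-methylpent-2-yn-1-ol
Product: 26 (S,Z)-5-TBSO-3-iodo-4-methylpent-2-en-1-ol, via cyclic alkenylalanate 25 (not isolated)
Conditions: Red-Al, Et2O, 0 °C to rt; I2, THF, −78 °C
Reagents that add atoms: iodine, II
Why: Alkoxide-directed trans-hydroalumination of the propargylic alcohol places Al, and then I, on the distal carbon C8 cis to C6H2O, which is the geometry the later syn-dihydroxylation needs.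

**Step 20**
Reactants: 26 (S,Z)-5-TBSO-3-iodo-4-methylpent-2-en-1-ol
Product: 27 alkenyl iodide with 6-O-TBDPS and 19-O-TBS
Conditions: TBDPSCl, imidazole, CH2Cl2, rt
Reagents that add atoms: tert-butyldiphenylsilyl chloride, CC(C)(C)[Si](Cl)(c1ccccc1)c1ccccc1
Why: Base-free silylation gives a primary ether that survives the later removal of the primary TBS groups.

**Step 21**
Reactants: 18 C9 aldehyde; 27 alkenyl iodide
Product: 28 allylic alcohol (C8–C9 bond, Z-C7=C8; C9 epimers)
Conditions: CrCl2 (4 equiv), NiCl2 (2 mol %), DMSO/THF, rt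
Reagents that add atoms: none
Why: Nozaki–Hiyama–Kishi coupling tolerates the acetates and keeps the geometry of the trisubstituted alkenyl iodide; the C9 configuration does not matter here because it is reset in steps 22 and 23.

**Step 22**
Reactants: 28 allylic alcohol
Product: 29 C9 enone
Conditions: Dess–Martin periodinane, CH2Cl2, 0 °C to rt
Reagents that add atoms: none
Why: Dess–Martin oxidation under neutral conditions leaves the Z-olefin and C17 unchanged.

**Step 23**
Reactants: 29 C9 enone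
Product: 30 (9S)-allylic alcohol
Conditions: NaBH4, CeCl3·7H2O, MeOH, −78 °C
Reagents that add atoms: none
Why: Luche 1,2-reduction under Felkin–Anh control: hydride attacks anti to C1, the largest group on C10, with C11 next to the carbonyl oxygen, which gives 9S, the epimer opposite to the one expected from carbon nucleophile addition to aldehyde 18.

**Step 24**
Reactants: 30 (9S)-allylic alcohol
Product: 31 9-acetate
Conditions: Ac2O, pyridine, DMAP (cat.), CH2Cl2, rt
Reagents that add atoms: acetic anhydride, CC(=O)OC(C)=O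
Why: Acetylation installs the permanent 9-acetate and prevents O9 from competing with O7 in the lactonisation.

**Step 25**
Reactants: 31 9-acetate
Product: 32 7,8-diol
Conditions: OsO4 (cat.), NMO, acetone/H2O, rt
Reagents that add atoms: N-methylmorpholine N-oxide (oxygen delivered through OsO4), C[N+]1([O-])CCOCC1; water, O
Why: Upjohn syn-dihydroxylation: the Z geometry fixes the C7/C8 relation, and in the A1,3-minimised rotamer (H9 eclipsing the olefin because C6 is cis to C9) osmium attacks the face anti to the bulky C10 ring substituent, giving 7S,8S (7R,8R in the target).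

**Step 26**
Reactants: 32 7,8-diol
Product: 33 tetraol (free 3-, 7-, 8- and 19-OH)
Conditions: HF·pyridine, pyridine, THF, 0 °C
Reagents that add atoms: none
Why: Buffered fluoride cleaves the two primary TBS ethers faster than the secondary 12-OTBS and the primary TBDPS ether, and the weakly acidic medium limits 2→3 acetyl migration.

**Step 27**
Reactants: 33 tetraol
Product: 35 γ-lactone C3 aldehyde, via lactol aldehyde 34 (not isolated)
Conditions: TEMPO (cat.), PhI(OAc)2, CH2Cl2, rt
Reagents that add atoms: none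
Why: Oxoammonium oxidation selective for primary alcohols turns C3 into the aldehyde and C19 into an aldehyde that closes on 7-OH to the five-membered lactol and is oxidised on to the lactone; C17 keeps CH3 trans to C9, which should also be the stable arrangement.

**Step 28**
Reactants: 35 γ-lactone C3 aldehyde
Product: 36 (3S)-2-bromoallyl carbinol
Conditions: 2,3-dibromopropene, CrCl2, cobalt phthalocyanine (cat.), THF, 0 °C to rt (no Ni)
Reagents that add atoms: 2,3-dibromopropene, C=C(Br)CBr
Why: Cr-mediated 2-haloallylation activates only the allylic C–Br bond and adds to the α-acetoxy aldehyde in the Cornforth/polar Felkin–Anh sense, giving the 2,3-anti relation (3S), with the bulky C1 reinforcing the bias.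

**Step 29**
Reactants: 36 (3S)-2-bromoallyl carbinol
Product: 37 2,3,9,14-tetraacetate
Conditions: Ac2O, pyridine, rt
Reagents that add atoms: acetic anhydride, CC(=O)OC(C)=O
Why: Acetylation of the secondary 3-OH without DMAP leaves the tertiary 8-OH free.

**Step 30**
Reactants: 37 2,3,9,14-tetraacetate
Product: 38 6,12-diol
Conditions: HF·pyridine, THF, rt
Reagents that add atoms: none
Why: Prolonged fluoride treatment removes the TBDPS and the remaining TBS ether in one operation under conditions that acetates, lactone and alkenyl bromide tolerate.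

**Step 31**
Reactants: 38 6,12-diol
Product: 39 12-keto C6 aldehyde
Conditions: Dess–Martin periodinane, pyridine, CH2Cl2, 0 °C
Reagents that add atoms: none
Why: One Dess–Martin oxidation converts both alcohols under buffered conditions that should not epimerise C7 or C11.

**Step 32**
Reactants: 39 12-keto C6 aldehyde
Product: 40 ten-membered (6R)-allylic alcohol with C5=C16H2
Conditions: CrCl2, chiral oxazoline–sulfonamide ligand (antipode for Re-face attack), Et3N, NiCl2·(2,9-dimethylphenanthroline) (cat.), MeCN/THF, 2 mM, rt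
Reagents that add atoms: none
Why: Intramolecular Nozaki–Hiyama–Kishi reaction: Ni inserts into C5–Br, the alkenylchromium(III) adds only to the aldehyde (ketone, esters and lactone are inert) and closes the ring at C5–C6, while the chiral chromium ligand directs attack to the Re face against the polar Felkin–Anh preference.

**Step 33**
Reactants: 40 ten-membered (6R)-allylic alcohol
Product: 41 C13=C14 enone, 6R alcohol
Conditions: DBU, CH2Cl2, 0 °C
Reagents that add atoms: none
Why: E1cB elimination (deprotonation at C13, loss of the 14-acetate) reveals the enone, and short exposure at 0 °C limits enolisation towards C11, whose β-methyl group was set kinetically.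

**Step 34**
Reactants: 41 C13=C14 enone, 6R alcohol
Product: 42 target CNP0391614.1
Conditions: PPh3, Cl3CC(O)CCl3, CH2Cl2, 0 °C
Reagents that add atoms: hexachloroacetone, O=C(C(Cl)(Cl)Cl)C(Cl)(Cl)Cl
Why: Appel-type deoxychlorination with PPh3/hexachloroacetone, the variant known to convert secondary allylic alcohols into unrearranged chlorides with inversion, turns 6R-OH into 6S-Cl; the tertiary 8-OH is too hindered to be activated.

**Compound list**

1 | (S)-4-(tert-butyldimethylsilyloxy)cyclopent-2-en-1-one | O=C1C[C@H](O[Si](C)(C)C(C)(C)C)C=C1 | starting material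
2 | trans-4-TBSO-3-methyl-1-(trimethylsilyloxy)cyclopent-1-ene | C[Si](C)(C)OC1=C[C@H](C)[C@@H](O[Si](C)(C)C(C)(C)C)C1 | intermediate
3 | (S)-4-TBSO-3-methylcyclopent-2-en-1-one | O=C1C[C@H](O[Si](C)(C)C(C)(C)C)C(C)=C1 | intermediate
4 | (S)-4-TBSO-2-iodo-3-methylcyclopent-2-en-1-one | O=C1C[C@H](O[Si](C)(C)C(C)(C)C)C(C)=C1I | intermediate
5 | (S)-2-(benzyloxymethyl)-4-TBSO-3-methylcyclopent-2-en-1-one | O=C1C[C@H](O[Si](C)(C)C(C)(C)C)C(C)=C1COCc1ccccc1 | intermediate
6 | but-2-yn-1-ol | CC#CCO | starting material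
7 | O,C-bis(chlorozirconocene) adduct of 6 (Cp drawn η1) | C/C(=C\CO[Zr](Cl)(C1C=CC=C1)C1C=CC=C1)[Zr](Cl)(C1C=CC=C1)C1C=CC=C1 | intermediate
8 | (E)-3-iodobut-2-en-1-ol | OC/C=C(\C)I | intermediate
9 | lithium (Z)-3-lithiobut-2-en-1-olate | [Li]OC/C=C(\C)[Li] | intermediate
10 | cyclopentenol diol (alkenyl trans to OTBS) | OC/C=C(\C)[C@@]1(O)C[C@H](O[Si](C)(C)C(C)(C)C)C(C)=C1COCc1ccccc1 | intermediate
11 | epoxy diol (1R,2S epoxide) | OC[C@@H]1O[C@@]1(C)[C@@]1(O)C[C@H](O[Si](C)(C)C(C)(C)C)C(C)=C1COCc1ccccc1 | intermediate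
12 | epoxy alcohol, 3-O-TBS | CC(C)(C)[Si](C)(C)OC[C@@H]1O[C@@]1(C)[C@@]1(O)C[C@H](O[Si](C)(C)C(C)(C)C)C(C)=C1COCc1ccccc1 | intermediate
13 | ring-expanded β-hydroxy ketone (14-ketone, C10=C11) | CC(C)(C)[Si](C)(C)OC[C@H](O)[C@@]1(C)C(=O)C[C@H](O[Si](C)(C)C(C)(C)C)C(C)=C1COCc1ccccc1 | intermediate
14 | saturated 14-ketone (H10, H11 α) | CC(C)(C)[Si](C)(C)OC[C@H](O)[C@@]1(C)C(=O)C[C@H](O[Si](C)(C)C(C)(C)C)[C@H](C)[C@@H]1COCc1ccccc1 | intermediate
15 | 2,14-diol (14β-OH) | CC(C)(C)[Si](C)(C)OC[C@H](O)[C@@]1(C)[C@H](O)C[C@H](O[Si](C)(C)C(C)(C)C)[C@H](C)[C@@H]1COCc1ccccc1 | intermediate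
16 | 2,14-diacetate | CC(C)(C)[Si](C)(C)OC[C@H](OC(C)=O)[C@@]1(C)[C@H](OC(C)=O)C[C@H](O[Si](C)(C)C(C)(C)C)[C@H](C)[C@@H]1COCc1ccccc1 | intermediate
17 | C9 primary alcohol | CC(C)(C)[Si](C)(C)OC[C@H](OC(C)=O)[C@@]1(C)[C@H](OC(C)=O)C[C@H](O[Si](C)(C)C(C)(C)C)[C@H](C)[C@@H]1CO | intermediate
18 | C9 aldehyde | CC(C)(C)[Si](C)(C)OC[C@H](OC(C)=O)[C@@]1(C)[C@H](OC(C)=O)C[C@H](O[Si](C)(C)C(C)(C)C)[C@H](C)[C@@H]1C=O | intermediate
19 | methyl (S)-3-hydroxy-2-methylpropanoate | COC(=O)[C@@H](C)CO | starting material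
20 | methyl (S)-3-TBSO-2-methylpropanoate | COC(=O)[C@@H](C)CO[Si](C)(C)C(C)(C)C | intermediate
21 | (S)-3-TBSO-2-methylpropanal | O=C[C@@H](C)CO[Si](C)(C)C(C)(C)C | intermediate
22 | (R)-tert-butyldimethyl(2-methylbut-3-ynyloxy)silane | C#C[C@@H](C)CO[Si](C)(C)C(C)(C)C | intermediate
23 | lithium acetylide of 22 | [Li]C#C[C@@H](C)CO[Si](C)(C)C(C)(C)C | intermediate
24 | (R)-5-TBSO-4-methylpent-2-yn-1-ol | OCC#C[C@@H](C)CO[Si](C)(C)C(C)(C)C | intermediate
25 | sodium cyclic alkenylalanate | [Na+].COCCO[Al-]1(OCCOC)OCC=C1[C@@H](C)CO[Si](C)(C)C(C)(C)C | intermediate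
26 | (S,Z)-5-TBSO-3-iodo-4-methylpent-2-en-1-ol | OC/C=C(\I)[C@@H](C)CO[Si](C)(C)C(C)(C)C | intermediate
27 | alkenyl iodide, 6-O-TBDPS, 19-O-TBS | CC(C)(C)[Si](OC/C=C(\I)[C@@H](C)CO[Si](C)(C)C(C)(C)C)(c1ccccc1)c1ccccc1 | intermediate
28 | coupled allylic alcohol (C9 epimers) | CC(C)(C)[Si](C)(C)OC[C@H](OC(C)=O)[C@@]1(C)[C@H](OC(C)=O)C[C@H](O[Si](C)(C)C(C)(C)C)[C@H](C)[C@@H]1C(O)/C(=C\CO[Si](c1ccccc1)(c1ccccc1)C(C)(C)C)[C@@H](C)CO[Si](C)(C)C(C)(C)C | intermediate
29 | C9 enone | CC(C)(C)[Si](C)(C)OC[C@H](OC(C)=O)[C@@]1(C)[C@H](OC(C)=O)C[C@H](O[Si](C)(C)C(C)(C)C)[C@H](C)[C@@H]1C(=O)/C(=C\CO[Si](c1ccccc1)(c1ccccc1)C(C)(C)C)[C@@H](C)CO[Si](C)(C)C(C)(C)C | intermediate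
30 | (9S)-allylic alcohol | CC(C)(C)[Si](C)(C)OC[C@H](OC(C)=O)[C@@]1(C)[C@H](OC(C)=O)C[C@H](O[Si](C)(C)C(C)(C)C)[C@H](C)[C@@H]1[C@H](O)/C(=C\CO[Si](c1ccccc1)(c1ccccc1)C(C)(C)C)[C@@H](C)CO[Si](C)(C)C(C)(C)C | intermediate
31 | 2,9,14-triacetate, Z-C7=C8 | CC(C)(C)[Si](C)(C)OC[C@H](OC(C)=O)[C@@]1(C)[C@H](OC(C)=O)C[C@H](O[Si](C)(C)C(C)(C)C)[C@H](C)[C@@H]1[C@H](OC(C)=O)/C(=C\CO[Si](c1ccccc1)(c1ccccc1)C(C)(C)C)[C@@H](C)CO[Si](C)(C)C(C)(C)C | intermediate
32 | 7,8-diol | CC(C)(C)[Si](C)(C)OC[C@H](OC(C)=O)[C@@]1(C)[C@H](OC(C)=O)C[C@H](O[Si](C)(C)C(C)(C)C)[C@H](C)[C@@H]1[C@H](OC(C)=O)[C@](O)([C@@H](C)CO[Si](C)(C)C(C)(C)C)[C@@H](O)CO[Si](c1ccccc1)(c1ccccc1)C(C)(C)C | intermediate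
33 | 3,7,8,19-tetraol | OC[C@H](OC(C)=O)[C@@]1(C)[C@H](OC(C)=O)C[C@H](O[Si](C)(C)C(C)(C)C)[C@H](C)[C@@H]1[C@H](OC(C)=O)[C@](O)([C@@H](C)CO)[C@@H](O)CO[Si](c1ccccc1)(c1ccccc1)C(C)(C)C | intermediate
34 | C19 lactol, C3 aldehyde | O=C[C@H](OC(C)=O)[C@@]1(C)[C@H](OC(C)=O)C[C@H](O[Si](C)(C)C(C)(C)C)[C@H](C)[C@@H]1[C@H](OC(C)=O)[C@]1(O)[C@@H](C)C(O)O[C@H]1CO[Si](c1ccccc1)(c1ccccc1)C(C)(C)C | intermediate
35 | γ-lactone, C3 aldehyde | O=C[C@H](OC(C)=O)[C@@]1(C)[C@H](OC(C)=O)C[C@H](O[Si](C)(C)C(C)(C)C)[C@H](C)[C@@H]1[C@H](OC(C)=O)[C@]1(O)[C@@H](C)C(=O)O[C@H]1CO[Si](c1ccccc1)(c1ccccc1)C(C)(C)C | intermediate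
36 | (3S)-2-bromoallyl carbinol | C=C(Br)C[C@H](O)[C@H](OC(C)=O)[C@@]1(C)[C@H](OC(C)=O)C[C@H](O[Si](C)(C)C(C)(C)C)[C@H](C)[C@@H]1[C@H](OC(C)=O)[C@]1(O)[C@@H](C)C(=O)O[C@H]1CO[Si](c1ccccc1)(c1ccccc1)C(C)(C)C | intermediate
37 | 2,3,9,14-tetraacetate | C=C(Br)C[C@H](OC(C)=O)[C@H](OC(C)=O)[C@@]1(C)[C@H](OC(C)=O)C[C@H](O[Si](C)(C)C(C)(C)C)[C@H](C)[C@@H]1[C@H](OC(C)=O)[C@]1(O)[C@@H](C)C(=O)O[C@H]1CO[Si](c1ccccc1)(c1ccccc1)C(C)(C)C | intermediate
38 | 6,12-diol | C=C(Br)C[C@H](OC(C)=O)[C@H](OC(C)=O)[C@@]1(C)[C@H](OC(C)=O)C[C@H](O)[C@H](C)[C@@H]1[C@H](OC(C)=O)[C@]1(O)[C@@H](C)C(=O)O[C@H]1CO | intermediate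
39 | 12-keto C6 aldehyde | C=C(Br)C[C@H](OC(C)=O)[C@H](OC(C)=O)[C@@]1(C)[C@H](OC(C)=O)CC(=O)[C@H](C)[C@@H]1[C@H](OC(C)=O)[C@]1(O)[C@@H](C)C(=O)O[C@H]1C=O | intermediate
40 | macrocyclic (6R)-alcohol, 14-acetoxy-12-ketone | C=C1C[C@H](OC(C)=O)[C@H](OC(C)=O)[C@@]2(C)[C@H](OC(C)=O)CC(=O)[C@H](C)[C@@H]2[C@H](OC(C)=O)[C@]2(O)[C@@H](C)C(=O)O[C@H]2[C@@H]1O | intermediate
41 | macrocyclic (6R)-alcohol, C13=C14 enone | C=C1C[C@H](OC(C)=O)[C@H](OC(C)=O)[C@@]2(C)C=CC(=O)[C@H](C)[C@@H]2[C@H](OC(C)=O)[C@]2(O)[C@@H](C)C(=O)O[C@H]2[C@@H]1O | intermediate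
42 | CNP0391614.1 (1S,2R,3S,6S,7R,8R,9S,10S,11R,17R) | C=C1C[C@H](OC(C)=O)[C@H](OC(C)=O)[C@@]2(C)C=CC(=O)[C@H](C)[C@@H]2[C@H](OC(C)=O)[C@]2(O)[C@@H](C)C(=O)O[C@H]2[C@H]1Cl | target

**Step count and risks**

Total step count: 34. Longest linear sequence: 27 steps (1–4, 6–14, 21–34), counted from 1.

Steps most likely to fail:

Step 10. Hydrogen uptake at the tetrasubstituted olefin next to quaternary C1 may be very slow, the catalyst may deactivate, or delivery may leak to the β face. The fallback sets out from 5 and comes back at 14. Enone 5 would be hydrogenated heterogeneously (H2, Pd/C poisoned with ethylenediamine, EtOAc) from the face anti to OTBS to give the all-cis cyclopentanone F1. Immediate addition of 9, transmetallated to cerium to suppress enolisation and β-alkoxide loss, from the open α face would give the saturated diol F2. Sharpless epoxidation would give the epoxy diol F3, and silylation the epoxy alcohol F4. The same Zn(II)-promoted semipinacol ring expansion would then lead directly to 14, now with migration of the tertiary sp3 carbon C10 with retention and in preference to C13H2.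

Step 32. Oligomerisation, slow oxidative addition of the alkenyl bromide, or attack on the wrong aldehyde face (the ligand has to override the substrate bias) may defeat the closure. The fallback sets out from 35 and comes back at 40.
- Aldehyde 35 would be propargylated (propargyl bromide, In, THF/H2O, same Cornforth control) to the homopropargylic alcohol F5.
- F5 would be acetylated to the alkyne tetraacetate F6, desilylated with HF·pyridine to the alkyne diol F7, and oxidised with Dess–Martin periodinane to the alkyne keto aldehyde F8.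
- A Ni(0)/bulky N-heterocyclic carbene catalysed reductive alkyne–aldehyde macrocyclisation with Et3SiH in the exo mode (C5–C6 bond, exocyclic methylene) would give the macrocyclic triethylsilyl ether F9.
- HF·pyridine would then release 40.

Step 34. Chloride may attack C16 in the SN2′ sense, or the alkoxyphosphonium ion may ionise with loss of configuration. The fallback sets out from 41 and comes back at 42. A rhenium(VII) oxo catalysed 1,3-transposition (Ph3SiOReO3, Et2O, 0 °C) would move the hydroxyl group to C16 and give the primary allylic alcohol F10 with the C5=C6 olefin. SOCl2 in Et2O without base would form the allylic chlorosulfite F11, which collapses by the SNi′ path and returns chlorine to C6 with regeneration of C5=C16H2. The face of delivery would then depend on the exposed side of the ring olefin and no longer on the C6 configuration of 41.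

**Further compounds**

F1 | step 10 | all-cis cyclopentanone | O=C1C[C@H](O[Si](C)(C)C(C)(C)C)[C@H](C)[C@@H]1COCc1ccccc1
F2 | step 10 | saturated diol | OC/C=C(\C)[C@@]1(O)C[C@H](O[Si](C)(C)C(C)(C)C)[C@H](C)[C@@H]1COCc1ccccc1
F3 | step 10 | epoxy diol | OC[C@@H]1O[C@@]1(C)[C@@]1(O)C[C@H](O[Si](C)(C)C(C)(C)C)[C@H](C)[C@@H]1COCc1ccccc1
F4 | step 10 | epoxy alcohol | CC(C)(C)[Si](C)(C)OC[C@@H]1O[C@@]1(C)[C@@]1(O)C[C@H](O[Si](C)(C)C(C)(C)C)[C@H](C)[C@@H]1COCc1ccccc1
F5 | step 32 | homopropargylic alcohol | C#CC[C@H](O)[C@H](OC(C)=O)[C@@]1(C)[C@H](OC(C)=O)C[C@H](O[Si](C)(C)C(C)(C)C)[C@H](C)[C@@H]1[C@H](OC(C)=O)[C@]1(O)[C@@H](C)C(=O)O[C@H]1CO[Si](c1ccccc1)(c1ccccc1)C(C)(C)C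
F6 | step 32 | alkyne tetraacetate | C#CC[C@H](OC(C)=O)[C@H](OC(C)=O)[C@@]1(C)[C@H](OC(C)=O)C[C@H](O[Si](C)(C)C(C)(C)C)[C@H](C)[C@@H]1[C@H](OC(C)=O)[C@]1(O)[C@@H](C)C(=O)O[C@H]1CO[Si](c1ccccc1)(c1ccccc1)C(C)(C)C
F7 | step 32 | alkyne diol | C#CC[C@H](OC(C)=O)[C@H](OC(C)=O)[C@@]1(C)[C@H](OC(C)=O)C[C@H](O)[C@H](C)[C@@H]1[C@H](OC(C)=O)[C@]1(O)[C@@H](C)C(=O)O[C@H]1CO
F8 | step 32 | alkyne keto aldehyde | C#CC[C@H](OC(C)=O)[C@H](OC(C)=O)[C@@]1(C)[C@H](OC(C)=O)CC(=O)[C@H](C)[C@@H]1[C@H](OC(C)=O)[C@]1(O)[C@@H](C)C(=O)O[C@H]1C=O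
F9 | step 32 | macrocyclic triethylsilyl ether | C=C1C[C@H](OC(C)=O)[C@H](OC(C)=O)[C@@]2(C)[C@H](OC(C)=O)CC(=O)[C@H](C)[C@@H]2[C@H](OC(C)=O)[C@]2(O)[C@@H](C)C(=O)O[C@H]2[C@@H]1O[Si](CC)(CC)CC
F10 | step 34 | primary allylic alcohol | C1[C@H](OC(C)=O)[C@H](OC(C)=O)[C@@]2(C)C=CC(=O)[C@H](C)[C@@H]2[C@H](OC(C)=O)[C@]2(O)[C@@H](C)C(=O)O[C@H]2/C=C1/CO
F11 | step 34 | allylic chlorosulfite | C1[C@H](OC(C)=O)[C@H](OC(C)=O)[C@@]2(C)C=CC(=O)[C@H](C)[C@@H]2[C@H](OC(C)=O)[C@]2(O)[C@@H](C)C(=O)O[C@H]2/C=C1/COS(=O)Cl
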